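## Analysis of the target

The target is a (2S)-flavanone. Ring A (C4a–C8a, hydroxyl at C7) is fused to the pyranone ring C (O1, C2, C3, C4=O), and C2 carries ring B. Ring B has a free hydroxyl at C3' and is fused through C4' (to O1'') and C5' (to C4'') to a 2,2-dimethylpyran ring D bearing a trans-3'',4''-diol, (3''R,4''S). C3'' and C4'' are adjacent, but C2 is separated from them by the whole of ring B, so neither set can direct the other and each needs its own source of asymmetry. C2 is the fragile centre: it is a benzylic aryl ether β to the C4 ketone, and any base that enolises C3 opens ring C to the 2'-hydroxychalcone, which recloses without facial preference. The C4'' hydroxyl is benzylic and ortho to the donor O1'', so acid can ionise it and scramble the trans relationship. The two phenols are electron-rich and must stay masked through the oxidative and organometallic steps. The difficulty is to create C2 enantioselectively without an enolisable ketone beside it and to bring the ketone in afterwards under neutral conditions. The feature used is that C3 and C4 of ring C are neighbours. Written as a C3=C4 alkene (a 2-aryl-2H-chromene), ring C holds C2 only as a secondary allylic, benzylic aryl ether carbon on O1. That is the product type of an asymmetric allylic etherification, and the alkene can be closed by olefin metathesis and later oxygenated at the benzylic C4.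

## Retrosynthetic reasoning

**Protecting groups (22 from 21 from 20).** The four hydroxyl groups are unmasked last. The Si–O bonds of the two silyl ethers on the diol of 21 are cut with buffered fluoride, and before that the two benzyl–oxygen bonds of 20 by hydrogenolysis. Both operations are neutral or weakly acidic, which is required once the C4 ketone is in place. Benzyl on the phenols and silyl on the diol survive every step in between.

**C4 oxygen (20 from 19 from 17).** The C4 carbonyl is traced to alcohol 19 and then, by cutting the C4–O bond, to alkene 17. C4 is the benzylic end of a styrene-type alkene conjugated to ring A, with the 7-benzyloxy group para to C4a. A hydrogen-atom-transfer hydration should therefore place oxygen on C4 only. The gain is that the ketone appears after C2 is set and ring C is closed, through two neutral steps.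

**Ring C (17 from 16).** The C3=C4 bond is cut. Cutting O1–C2 instead would call for an oxa-Michael closure onto an enone, which is reversible under base. Cutting C2–C1' would require an asymmetric conjugate arylation, and cutting C4–C4a an acylation under strong acid. Only the C3=C4 cut leaves a precursor, diene 16, in which C2 is a plain ether stereocentre and the bond to be formed is remote from it. The forward reaction has to join two terminal alkenes on a 1,7-diene without moving either double bond.

**O1–C2 bond (16 from 12 and 15).** This cut divides the molecule into the ring B/D cinnamyl carbonate 12 and the ring A phenol 15. An iridium-catalysed allylic etherification must deliver the branched ether and set C2 as S under catalyst control. The phenol already carries its vinyl group, so the nucleophile is electron-rich (a poor leaving group in the product) and no basic ylide is needed after C2 exists.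

**Ring A piece (15 from 14 from 13).** The vinyl group comes from methylenation of the aldehyde of 14. The benzyl ether comes from alkylation of the 4-hydroxyl of 13, which is the one not hydrogen-bonded to the formyl group.

**Allylic carbonate (12 from 11 from 10 from 9).** These are functional group changes only: the carbonate C–O bond, reduction of the ester to the allylic alcohol, and silylation of the diol at the ester stage.

**Ring D stereocentres (9 from 8 from 7).** The C4''–O bond is cut as a hydrolytic trans opening of epoxide 8 at its benzylic carbon. Both epoxide C–O bonds are then cut to the cis alkene of the 2,2-dimethylchromene 7. This alkene belongs to the substrate class for which manganese–salen oxygen transfer is most dependable. The other alkene of 7 is trans and electron-poor and is left alone.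

**Ring D skeleton (7 from 6 from 4 via 5 from 3 from 1 and 2).** The acrylate C=C bond is cut to aldehyde 6. The pyran ring is cut at the C5'–C4'' aryl–carbon bond, which a propargyl Claisen cascade forms from ether 4 through allenylphenol 5. The O–C(CH3)2 bond goes back to the more acidic para-hydroxyl of 1 and chloride 2. Only one ortho position of 4 is free, so ring D can form in one orientation only.

## Alternatives that were turned down

**Alternative 1:** The disconnection is the C3''–C4'' bond of ring D. In the forward sense the dialdehyde A1 (3-(benzyloxy)-5-bromo-2-[(2-methyl-1-oxopropan-2-yl)oxy]benzaldehyde) is treated with a chiral aminoindanol-derived triazolium carbene. The aryl aldehyde becomes the acyl anion equivalent and adds to the tethered aliphatic aldehyde, closing ring D as the ketol A2 ((3S)-8-(benzyloxy)-6-bromo-3-hydroxy-2,2-dimethylchroman-4-one, spatially the C3'' configuration of the target).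
- For it: one organocatalytic C–C bond formation makes ring D and a stereocentre. It needs no metal, no high-temperature rearrangement and no labile epoxide, and the acceptor aldehyde has a quaternary α-carbon and cannot self-condense.
- Against it: the new stereocentre of A2 bears a hydrogen α to an aryl ketone in the basic medium that generates the carbene, so enolisation and ene-diol isomerisation threaten it. C4'' then needs a second, diastereoselective step (hydroxyl-directed hydride delivery for the trans-diol). The sequence ends at an aryl bromide, so the carbon that becomes C2 and all of ring C are still to be made.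
- Comparison: for ring D alone it is at least as elegant. The chosen route instead takes both ring D centres from one oxygen transfer followed by a stereospecific opening, carries the future C2 carbon from the first step, and solves C2, which this alternative leaves open.

**Alternative 2:** The disconnection is C5'–C4'' together with O1''–C2''. The bromomagnesium phenoxide of A3 (2-(benzyloxy)-4-bromophenol) adds through its free ortho carbon to the epoxy aldehyde A4 ((2S)-3,3-dimethyloxirane-2-carbaldehyde) in a magnesium-templated ortho-hydroxyalkylation. The phenol oxygen then opens the epoxide at its tertiary carbon to give the trans-diol A5 ((3R,4S)-8-(benzyloxy)-6-bromo-2,2-dimethylchroman-3,4-diol).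
- For it: it is the shortest entry to ring D, with two bonds, the ring and C4'' formed in one flask, and A3 has a single free ortho position. On step count for ring D it is clearly stronger than the chosen route.
- Against it: the C4'' configuration depends on whether the aldehyde reacts through a magnesium chelate to the epoxide oxygen or through an open Felkin-type arrangement, and that balance is hard to predict. The epoxide must open 6-endo at the tertiary carbon against a 5-exo attack at the secondary carbon that would give a dihydrobenzofuran. A4 is small, volatile and prone to oligomerise. As in alternative 1, C2 and ring C are not addressed.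
- Comparison: the chosen route gives up step economy in ring D for a predictable absolute and relative configuration, and puts its one uncertain operation in ring C.

**Alternative 3:** Ring C is cut at C4a–C4, C4–C3 and O1–C2, giving the iodophenol A6 (5-(benzyloxy)-2-iodophenol), the aryl alkyne A7 (the 6-ethynyl ring B/D unit with the silylated diol) and a one-carbon carbonyl unit. A palladium-catalysed carbonylative coupling in a secondary amine gives the alkynone, which cyclises 6-endo to the flavone A8. Enantioselective conjugate reduction of C2=C3 of A8 would then give 20.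
- For it: it is the most convergent plan, with three bonds in one step. A8 is robust and has no C2 stereocentre to protect. It reaches 20 in one step after ring closure, where the chosen route needs two; on that point it is stronger.
- Against it: the only step that creates C2 is a conjugate reduction of a 2-aryl chromone. This is a vinylogous ester whose β-carbon carries an aryl group and oxygen, so it is poorly electrophilic and prone to over-reduction at C4. The immediate product is the C4 enolate of the flavanone, the species from which ring C opens, so the stereocentre is formed and endangered in the same medium. The carbonylative step can also divert to the 5-exo aurone.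
- Comparison: the chosen strategy makes C2 by a well-understood substitution at a carbon with no carbonyl neighbour and adds the ketone afterwards under neutral conditions. The price is two redox steps and the handling of a sensitive flav-3-ene.

Key step: step 13

Assumption: the (R,R)-manganese–salen catalyst is taken to give the (3R,4R)-epoxide and the (Sa,Sc,Sc)-phosphoramidite–iridium catalyst the (S)-allyl aryl ether, following the usual sense of induction of these catalyst families with 2,2-dimethylchromenes and cinnamyl carbonates; if a check on the first batch shows the opposite sense for either, the mirror-image catalyst is used and nothing else changes.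

## Route

Step 1
Reactants: 1 3,4-dihydroxybenzaldehyde; 2 3-chloro-3-methylbut-1-yne
Product: 3 3-hydroxy-4-[(2-methylbut-3-yn-2-yl)oxy]benzaldehyde
Conditions: DBU (1.1 equiv), CuCl2·2H2O (0.5 mol %), MeCN, 0 °C to rt
Reagents that add atoms: none
Why: Copper-catalysed propargylic etherification of a phenoxide with a tertiary propargylic chloride; the 4-hydroxyl is para to the formyl group and much more acidic than the 3-hydroxyl, so one equivalent of base forms the 4-phenoxide and the ether is formed there.

Step 2
Reactants: 3 3-hydroxy-4-[(2-methylbut-3-yn-2-yl)oxy]benzaldehyde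
Product: 4 3-(benzyloxy)-4-[(2-methylbut-3-yn-2-yl)oxy]benzaldehyde
Conditions: BnBr, K2CO3, DMF, rt
Reagents that add atoms: benzyl bromide, BrCc1ccccc1
Why: Williamson etherification of the only remaining phenol; it masks the future C3' hydroxyl before the thermal step and blocks that ortho position.

Step 3
Reactants: 4 3-(benzyloxy)-4-[(2-methylbut-3-yn-2-yl)oxy]benzaldehyde
Product: 6 8-(benzyloxy)-2,2-dimethyl-2H-chromene-6-carbaldehyde, via allenylphenol 5 (not isolated)
Conditions: PhNEt2, 180 °C
Reagents that add atoms: none
Why: Aromatic propargyl Claisen rearrangement to the ortho-allenylphenol 5, then [1,5]-hydrogen shift and oxa-6π electrocyclisation; only one ortho position is unsubstituted, so ring D forms in a single orientation with the benzyloxy group at C8 and the formyl group at C6.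

Step 4
Reactants: 6 8-(benzyloxy)-2,2-dimethyl-2H-chromene-6-carbaldehyde
Product: 7 ethyl (2E)-3-[8-(benzyloxy)-2,2-dimethyl-2H-chromen-6-yl]prop-2-enoate
Conditions: Ph3P=CHCO2Et, toluene, 80 °C
Reagents that add atoms: ethyl (triphenylphosphoranylidene)acetate, CCOC(=O)C=P(c1ccccc1)(c1ccccc1)c1ccccc1
Why: Wittig olefination with a stabilised ylide, which should give the E-acrylate; it adds the two carbons that become C3 and the carbon lost in the metathesis, while the aldehyde carbon becomes C2.

Step 5
Reactants: 7 ethyl (2E)-3-[8-(benzyloxy)-2,2-dimethyl-2H-chromen-6-yl]prop-2-enoate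
Product: 8 ethyl (2E)-3-[(3R,4R)-8-(benzyloxy)-3,4-epoxy-2,2-dimethylchroman-6-yl]prop-2-enoate
Conditions: (R,R)-Jacobsen catalyst [(R,R)-N,N'-bis(3,5-di-tert-butylsalicylidene)-1,2-cyclohexanediaminomanganese chloride] (4 mol %), 4-phenylpyridine N-oxide (20 mol %), aq. NaOCl (pH 11.3), CH2Cl2, 0 °C
Reagents that add atoms: sodium hypochlorite, [Na+].[O-]Cl
Why: Jacobsen epoxidation; the oxomanganese species transfers oxygen to the cis-disubstituted, electron-rich chromene alkene with the face chosen by the chiral diamine backbone, and 2,2-dimethylchromenes are the best substrate class for this catalyst; the trans, electron-poor acrylate alkene is not attacked by this electrophilic oxidant.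

Step 6
Reactants: 8 ethyl (2E)-3-[(3R,4R)-8-(benzyloxy)-3,4-epoxy-2,2-dimethylchroman-6-yl]prop-2-enoate
Product: 9 ethyl (2E)-3-[(3R,4S)-8-(benzyloxy)-3,4-dihydroxy-2,2-dimethylchroman-6-yl]prop-2-enoate
Conditions: HClO4 (cat.), THF/H2O, 0 °C
Reagents that add atoms: water, O
Why: Acid-catalysed hydrolysis of a benzylic epoxide; water attacks the protonated epoxide at the benzylic C4 from the face opposite the oxygen, so C4 is inverted and C3 keeps its C–O bond, giving the trans (3R,4S)-diol; the ring oxygen is para to the electron-withdrawing acrylate and no donor sits para to C4a, which disfavours a free benzylic cation.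

Step 7
Reactants: 9 ethyl (2E)-3-[(3R,4S)-8-(benzyloxy)-3,4-dihydroxy-2,2-dimethylchroman-6-yl]prop-2-enoate
Product: 10 ethyl (2E)-3-[(3R,4S)-8-(benzyloxy)-3,4-bis(tert-butyldimethylsilyloxy)-2,2-dimethylchroman-6-yl]prop-2-enoate
Conditions: TBSOTf (3 equiv), 2,6-lutidine, CH2Cl2, 0 °C to rt
Reagents that add atoms: tert-butyldimethylsilyl trifluoromethanesulfonate, CC(C)(C)[Si](C)(C)OS(=O)(=O)C(F)(F)F
Why: Silylation with a silyl triflate, reactive enough for the hindered C3 hydroxyl next to the gem-dimethyl carbon; the bulky ethers also shield the benzylic C4–O bond from ionisation and hydrogenolysis later.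

Step 8
Reactants: 10 ethyl (2E)-3-[(3R,4S)-8-(benzyloxy)-3,4-bis(tert-butyldimethylsilyloxy)-2,2-dimethylchroman-6-yl]prop-2-enoate
Product: 11 (2E)-3-[(3R,4S)-8-(benzyloxy)-3,4-bis(tert-butyldimethylsilyloxy)-2,2-dimethylchroman-6-yl]prop-2-en-1-ol
Conditions: i-Bu2AlH (2.5 equiv), CH2Cl2, -78 °C; Rochelle salt work-up
Reagents that add atoms: none
Why: 1,2-Reduction of an α,β-unsaturated ester by an aluminium hydride at low temperature gives the allylic alcohol with the E-alkene intact; silyl and benzyl ethers are inert.

Step 9
Reactants: 11 (2E)-3-[(3R,4S)-8-(benzyloxy)-3,4-bis(tert-butyldimethylsilyloxy)-2,2-dimethylchroman-6-yl]prop-2-en-1-ol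
Product: 12 methyl (2E)-3-[(3R,4S)-8-(benzyloxy)-3,4-bis(tert-butyldimethylsilyloxy)-2,2-dimethylchroman-6-yl]prop-2-en-1-yl carbonate
Conditions: ClCO2Me, pyridine, CH2Cl2, 0 °C
Reagents that add atoms: methyl chloroformate, COC(=O)Cl
Why: Acylation of the primary allylic alcohol to the methyl carbonate, the leaving group that the iridium catalyst ionises.

Step 10
Reactants: 13 2,4-dihydroxybenzaldehyde
Product: 14 4-(benzyloxy)-2-hydroxybenzaldehyde
Conditions: BnBr, NaHCO3, MeCN, 80 °C
Reagents that add atoms: benzyl bromide, BrCc1ccccc1
Why: Site-selective Williamson etherification; the 2-hydroxyl is held in a hydrogen bond to the formyl group and is not alkylated with the weak base, so only the 4-hydroxyl reacts.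

Step 11
Reactants: 14 4-(benzyloxy)-2-hydroxybenzaldehyde
Product: 15 5-(benzyloxy)-2-ethenylphenol
Conditions: Ph3PCH3Br (2.4 equiv), KOtBu (2.4 equiv), THF, 0 °C to rt
Reagents that add atoms: methyltriphenylphosphonium bromide, C[P+](c1ccccc1)(c1ccccc1)c1ccccc1.[Br-]
Why: Wittig methylenation of a salicylaldehyde; the first equivalent of ylide deprotonates the phenol and the second olefinates the aldehyde; doing it here means no basic ylide meets the C2 centre later.

Step 12
Reactants: 12 methyl (2E)-3-[(3R,4S)-8-(benzyloxy)-3,4-bis(tert-butyldimethylsilyloxy)-2,2-dimethylchroman-6-yl]prop-2-en-1-yl carbonate; 15 5-(benzyloxy)-2-ethenylphenol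
Product: 16 (3R,4S)-8-(benzyloxy)-6-{(1S)-1-[5-(benzyloxy)-2-ethenylphenoxy]prop-2-en-1-yl}-3,4-bis(tert-butyldimethylsilyloxy)-2,2-dimethylchroman
Conditions: [Ir(cod)Cl]2 (2 mol %), (Sa,Sc,Sc)-O,O'-(1,1'-binaphthyl-2,2'-diyl)-N,N-bis(1-phenylethyl)phosphoramidite (4 mol %), pre-activated with n-PrNH2; lithium aryloxide of 15 (n-BuLi, THF, 0 °C); THF, rt to 40 °C
Reagents that add atoms: none
Why: Iridium-catalysed asymmetric allylic etherification; the cyclometallated iridium–phosphoramidite complex ionises the carbonate to a π-allyl complex and the aryloxide attacks the aryl-substituted terminus anti to the metal, giving the branched ether, with the ligand choosing the face and so setting C2 as S independently of the distant ring D centres; 2-vinylphenoxides are competent nucleophiles here, and this electron-rich aryloxide is a poor leaving group, which limits re-ionisation of the product.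

Step 13
Reactants: 16 (3R,4S)-8-(benzyloxy)-6-{(1S)-1-[5-(benzyloxy)-2-ethenylphenoxy]prop-2-en-1-yl}-3,4-bis(tert-butyldimethylsilyloxy)-2,2-dimethylchroman
Product: 17 (2S)-7-(benzyloxy)-2-[(3R,4S)-8-(benzyloxy)-3,4-bis(tert-butyldimethylsilyloxy)-2,2-dimethylchroman-6-yl]-2H-chromene
Conditions: second-generation Grubbs catalyst, (H2IMes)(PCy3)Cl2Ru=CHPh (5 mol %), 1,4-benzoquinone (10 mol %), CH2Cl2 (0.01 M), 35 °C, dark
Reagents that add atoms: none
Why: Ring-closing olefin metathesis of a 2-vinylphenyl allyl ether, the standard metathesis entry to 2-substituted 2H-chromenes. The ruthenium benzylidene exchanges with one of the two terminal alkenes (loading on the ring A styrene gives an ortho-alkoxybenzylidene that stays active), the new alkylidene adds to the second alkene in a [2+2] sense, and cycloreversion of the ruthenacyclobutane releases ethene and the chromene. Ring C closes as a six-membered ring from a 1,7-diene whose two termini are held together by the aryl ether, so the new C3=C4 bond is endocyclic and necessarily cis, and at high dilution closure should outrun intermolecular coupling of the styrenes. No stereocentre is formed, and C2 is carried through unchanged because no bond to it is made or broken. The selectivity needed is reaction of the two terminal alkenes only, without migration of either double bond: the substrate has no other alkene, 1,4-benzoquinone intercepts ruthenium hydrides that could move the allyl ether alkene onto C2 or the product alkene to C2=C3, and the neutral, base-free medium leaves the benzylic allylic C2–O1 bond intact. The reaction is kept at or below 40 °C in the dark and the product is purified on base-washed silica, since a 2-aryl-2H-chromene can open to an ortho-quinone methide on heating or irradiation and can ionise at C2–O1 with acid.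

Step 14
Reactants: 17 (2S)-7-(benzyloxy)-2-[(3R,4S)-8-(benzyloxy)-3,4-bis(tert-butyldimethylsilyloxy)-2,2-dimethylchroman-6-yl]-2H-chromene
Product: 19 (2S,4RS)-7-(benzyloxy)-2-[(3R,4S)-8-(benzyloxy)-3,4-bis(tert-butyldimethylsilyloxy)-2,2-dimethylchroman-6-yl]chroman-4-ol, via C4 hydroperoxide 18 (not isolated)
Conditions: Mn(dpm)3 (10 mol %), PhSiH3, O2 (1 atm), i-PrOH/CH2Cl2, 0 °C to rt; then PPh3
Reagents that add atoms: dioxygen, O=O
Why: Mukaiyama hydration by hydrogen atom transfer; the manganese hydride formed from Mn(dpm)3 and the silane delivers a hydrogen atom to C3, leaving the more stable benzylic radical at C4 (conjugated to ring A, 7-benzyloxy para), which dioxygen traps as hydroperoxide 18 and triphenylphosphine reduces to the alcohol; the C4 configuration is irrelevant because that carbon is oxidised next, and the neutral medium does not ionise C2–O1.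

Step 15
Reactants: 19 (2S,4RS)-7-(benzyloxy)-2-[(3R,4S)-8-(benzyloxy)-3,4-bis(tert-butyldimethylsilyloxy)-2,2-dimethylchroman-6-yl]chroman-4-ol
Product: 20 (2S)-7-(benzyloxy)-2-[(3R,4S)-8-(benzyloxy)-3,4-bis(tert-butyldimethylsilyloxy)-2,2-dimethylchroman-6-yl]chroman-4-one
Conditions: Dess–Martin periodinane, NaHCO3, CH2Cl2, 0 °C to rt
Reagents that add atoms: none
Why: Dess–Martin oxidation of a secondary benzylic alcohol under buffered, non-basic conditions; C3 is not enolised, so ring C does not open and C2 keeps its configuration; both C4 epimers converge on one ketone.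

Step 16
Reactants: 20 (2S)-7-(benzyloxy)-2-[(3R,4S)-8-(benzyloxy)-3,4-bis(tert-butyldimethylsilyloxy)-2,2-dimethylchroman-6-yl]chroman-4-one
Product: 21 (2S)-2-[(3R,4S)-3,4-bis(tert-butyldimethylsilyloxy)-8-hydroxy-2,2-dimethylchroman-6-yl]-7-hydroxychroman-4-one
Conditions: H2 (1 atm), 10 % Pd/C, EtOAc, rt, stopped after uptake of two equivalents
Reagents that add atoms: none
Why: Hydrogenolysis of aryl benzyl ethers, which under neutral conditions in ethyl acetate is much faster than cleavage of the cyclic benzylic C2–O1 bond or of the hindered silylated benzylic C4''–O bond; no acid or base is present, so C2 is safe.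

Step 17
Reactants: 21 (2S)-2-[(3R,4S)-3,4-bis(tert-butyldimethylsilyloxy)-8-hydroxy-2,2-dimethylchroman-6-yl]-7-hydroxychroman-4-one
Product: 22 (2S)-7-hydroxy-2-[(3R,4S)-3,4,8-trihydroxy-2,2-dimethylchroman-6-yl]chroman-4-one
Conditions: HF·pyridine, pyridine, THF, 0 °C to rt
Reagents that add atoms: none
Why: Fluoride desilylation with buffered hydrogen fluoride; the weakly acidic medium does not enolise C3 or open ring C, as basic fluoride with free phenols could, and is too weak to ionise the benzylic C4''–O bond.

## Compound list

1 | 3,4-dihydroxybenzaldehyde | O=Cc1ccc(O)c(O)c1 | starting material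
2 | 3-chloro-3-methylbut-1-yne | CC(C)(Cl)C#C | starting material
3 | 3-hydroxy-4-[(2-methylbut-3-yn-2-yl)oxy]benzaldehyde | O=Cc1ccc(OC(C)(C)C#C)c(O)c1 | intermediate
4 | 3-(benzyloxy)-4-[(2-methylbut-3-yn-2-yl)oxy]benzaldehyde | O=Cc1ccc(OC(C)(C)C#C)c(OCc2ccccc2)c1 | intermediate
5 | 3-(benzyloxy)-4-hydroxy-5-(3-methylbuta-1,2-dien-1-yl)benzaldehyde | O=Cc1cc(C=C=C(C)C)c(O)c(OCc2ccccc2)c1 | intermediate
6 | 8-(benzyloxy)-2,2-dimethyl-2H-chromene-6-carbaldehyde | CC1(C)C=Cc2cc(C=O)cc(OCc3ccccc3)c2O1 | intermediate
7 | ethyl (2E)-3-[8-(benzyloxy)-2,2-dimethyl-2H-chromen-6-yl]prop-2-enoate | CC1(C)Oc2c(OCc3ccccc3)cc(/C=C/C(=O)OCC)cc2C=C1 | intermediate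
8 | ethyl (2E)-3-[(3R,4R)-8-(benzyloxy)-3,4-epoxy-2,2-dimethylchroman-6-yl]prop-2-enoate | CC1(C)Oc2c(OCc3ccccc3)cc(/C=C/C(=O)OCC)cc2[C@H]2O[C@@H]12 | intermediate
9 | ethyl (2E)-3-[(3R,4S)-8-(benzyloxy)-3,4-dihydroxy-2,2-dimethylchroman-6-yl]prop-2-enoate | CC1(C)Oc2c(OCc3ccccc3)cc(/C=C/C(=O)OCC)cc2[C@H](O)[C@H]1O | intermediate
10 | ethyl (2E)-3-[(3R,4S)-8-(benzyloxy)-3,4-bis(tert-butyldimethylsilyloxy)-2,2-dimethylchroman-6-yl]prop-2-enoate | CC1(C)Oc2c(OCc3ccccc3)cc(/C=C/C(=O)OCC)cc2[C@H](O[Si](C)(C)C(C)(C)C)[C@H]1O[Si](C)(C)C(C)(C)C | intermediate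
11 | (2E)-3-[(3R,4S)-8-(benzyloxy)-3,4-bis(tert-butyldimethylsilyloxy)-2,2-dimethylchroman-6-yl]prop-2-en-1-ol | CC1(C)Oc2c(OCc3ccccc3)cc(/C=C/CO)cc2[C@H](O[Si](C)(C)C(C)(C)C)[C@H]1O[Si](C)(C)C(C)(C)C | intermediate
12 | methyl (2E)-3-[(3R,4S)-8-(benzyloxy)-3,4-bis(tert-butyldimethylsilyloxy)-2,2-dimethylchroman-6-yl]prop-2-en-1-yl carbonate | CC1(C)Oc2c(OCc3ccccc3)cc(/C=C/COC(=O)OC)cc2[C@H](O[Si](C)(C)C(C)(C)C)[C@H]1O[Si](C)(C)C(C)(C)C | intermediate
13 | 2,4-dihydroxybenzaldehyde | O=Cc1ccc(O)cc1O | starting material
14 | 4-(benzyloxy)-2-hydroxybenzaldehyde | O=Cc1ccc(OCc2ccccc2)cc1O | intermediate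
15 | 5-(benzyloxy)-2-ethenylphenol | C=Cc1ccc(OCc2ccccc2)cc1O | intermediate
16 | (3R,4S)-8-(benzyloxy)-6-{(1S)-1-[5-(benzyloxy)-2-ethenylphenoxy]prop-2-en-1-yl}-3,4-bis(tert-butyldimethylsilyloxy)-2,2-dimethylchroman | CC1(C)Oc2c(OCc3ccccc3)cc([C@@H](Oc3cc(OCc4ccccc4)ccc3C=C)C=C)cc2[C@H](O[Si](C)(C)C(C)(C)C)[C@H]1O[Si](C)(C)C(C)(C)C | intermediate
17 | (2S)-7-(benzyloxy)-2-[(3R,4S)-8-(benzyloxy)-3,4-bis(tert-butyldimethylsilyloxy)-2,2-dimethylchroman-6-yl]-2H-chromene | CC1(C)Oc2c(OCc3ccccc3)cc([C@@H]3C=Cc4ccc(OCc5ccccc5)cc4O3)cc2[C@H](O[Si](C)(C)C(C)(C)C)[C@H]1O[Si](C)(C)C(C)(C)C | intermediate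
18 | (2S,4RS)-7-(benzyloxy)-2-[(3R,4S)-8-(benzyloxy)-3,4-bis(tert-butyldimethylsilyloxy)-2,2-dimethylchroman-6-yl]chroman-4-yl hydroperoxide | CC1(C)Oc2c(OCc3ccccc3)cc([C@@H]3CC(OO)c4ccc(OCc5ccccc5)cc4O3)cc2[C@H](O[Si](C)(C)C(C)(C)C)[C@H]1O[Si](C)(C)C(C)(C)C | intermediate
19 | (2S,4RS)-7-(benzyloxy)-2-[(3R,4S)-8-(benzyloxy)-3,4-bis(tert-butyldimethylsilyloxy)-2,2-dimethylchroman-6-yl]chroman-4-ol | CC1(C)Oc2c(OCc3ccccc3)cc([C@@H]3CC(O)c4ccc(OCc5ccccc5)cc4O3)cc2[C@H](O[Si](C)(C)C(C)(C)C)[C@H]1O[Si](C)(C)C(C)(C)C | intermediate
20 | (2S)-7-(benzyloxy)-2-[(3R,4S)-8-(benzyloxy)-3,4-bis(tert-butyldimethylsilyloxy)-2,2-dimethylchroman-6-yl]chroman-4-one | CC1(C)Oc2c(OCc3ccccc3)cc([C@@H]3CC(=O)c4ccc(OCc5ccccc5)cc4O3)cc2[C@H](O[Si](C)(C)C(C)(C)C)[C@H]1O[Si](C)(C)C(C)(C)C | intermediate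
21 | (2S)-2-[(3R,4S)-3,4-bis(tert-butyldimethylsilyloxy)-8-hydroxy-2,2-dimethylchroman-6-yl]-7-hydroxychroman-4-one | CC1(C)Oc2c(O)cc([C@@H]3CC(=O)c4ccc(O)cc4O3)cc2[C@H](O[Si](C)(C)C(C)(C)C)[C@H]1O[Si](C)(C)C(C)(C)C | intermediate
22 | (2S)-7-hydroxy-2-[(3R,4S)-3,4,8-trihydroxy-2,2-dimethylchroman-6-yl]chroman-4-one | CC1(C)Oc2c(O)cc([C@@H]3CC(=O)c4ccc(O)cc4O3)cc2[C@H](O)[C@H]1O | target

## Step count and least certain steps

Total: 17 steps. Longest linear sequence: 15 steps (steps 1–9 and 12–17, from 1); the ring A branch (steps 10 and 11) joins at step 12.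

**Step 13 (key step).** The most probable failure is migration of a double bond under ruthenium hydride catalysis (the allyl ether alkene onto C2, or the product alkene to C2=C3), together with opening of the 2H-chromene during isolation by heterolysis of C2–O1 on acidic supports or by thermal or photochemical electrocyclic opening. Each of these erases C2. The fallback sets out from 12 and comes back at 20. It avoids the flav-3-ene by placing the C4 oxygen on the ring A alkene before metathesis. Carbonate 12 is etherified under the conditions of step 12 with the lithium salt of commercial 1-[4-(benzyloxy)-2-hydroxyphenyl]ethanone to give the (S)-configured 2-acetyl-5-(benzyloxy)phenyl 1-arylallyl ether F1. TBSOTf and Et3N in CH2Cl2 convert the methyl ketone into the 1-silyloxyvinyl compound F2; the enolate has no β-leaving group and C2 is not involved. Ring-closing metathesis of the silyl enol ether with the allyl alkene, a known route to cyclic silyl enol ethers with second-generation Grubbs catalyst, gives the 4-silyloxy-2H-chromene F3. Hydrolysis of the enol ether with oxalic acid in wet THF then gives 20 directly, which also makes steps 14 and 15 unnecessary.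

**Step 12.** The likely problem lies with the styrene-bearing nucleophile. Its oligomerisation, or binding of its vinyl group to the cationic iridium centre, would slow the substitution, and a slow substitution lets the product re-ionise (it carries an electron-rich aryl group on the allylic carbon) with loss of branched selectivity and of enantiomeric purity. The fallback sets out from 12 and 14 and comes back at 16. The lithium salt of 14, which has no alkene, is used as the nucleophile under the same catalyst to give the (S)-configured 5-(benzyloxy)-2-formylphenyl 1-arylallyl ether F4. Its non-enolisable aldehyde is then methylenated with Ph3P=CH2 (from Ph3PCH3Br and KHMDS, THF, -78 to 0 °C), a reagent not basic enough to remove the C2 hydrogen, to give 16.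

**Step 14.** The likely problem is hydrogen atom transfer without oxygen capture (reduction of the alkene to the flavan) or radical side reactions at the benzylic C2–H, so that C4 oxygenation is incomplete. The fallback sets out from 17 and comes back at 19 by a two-electron Markovnikov hydroboration in place of the radical hydration. Catecholborane with [Rh(cod)2]BF4 and 1,4-bis(diphenylphosphino)butane in THF at -20 °C places boron at the benzylic C4, as cationic rhodium does with vinylarenes, to give the C4 catecholboronate F5. Oxidation with NaBO3·4H2O in THF/H2O gives 19.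

**Step 6.** The likely problem is partial ionisation of the protonated epoxide to a benzylic cation before water attacks, which would erode the trans selectivity at C4''. The fallback sets out from 8 and comes back at 9 by replacing the acid-catalysed opening with a bimolecular one. KOH in DMSO/H2O at 60 °C opens the epoxide at the less hindered benzylic C4 with inversion and saponifies the ester at the same time, giving after acidification the trans-dihydroxy cinnamic acid F6. Selective alkylation of the carboxylate with EtI and K2CO3 in DMF returns 9.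

**Step 1.** The likely problem is incomplete site selectivity or double alkylation with the slow tertiary chloride, or copper-mediated oxidation of the free catechol. The fallback sets out from 1 and comes back at 4 by temporarily marking the para-hydroxyl with a reactive primary halide. Allyl bromide and NaHCO3 in DMF give 4-(allyloxy)-3-hydroxybenzaldehyde F7. Benzyl bromide and K2CO3 give 4-(allyloxy)-3-(benzyloxy)benzaldehyde F8. Pd(PPh3)4 with morpholine removes the allyl group to give 3-(benzyloxy)-4-hydroxybenzaldehyde F9. This single phenol is then etherified with 2 under the conditions of step 1 to give 4.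

## Further compounds

F1 | step 13 | 1-[4-(benzyloxy)-2-{(1S)-1-[(3R,4S)-8-(benzyloxy)-3,4-bis(tert-butyldimethylsilyloxy)-2,2-dimethylchroman-6-yl]prop-2-en-1-yloxy}phenyl]ethanone | CC1(C)Oc2c(OCc3ccccc3)cc([C@@H](Oc3cc(OCc4ccccc4)ccc3C(C)=O)C=C)cc2[C@H](O[Si](C)(C)C(C)(C)C)[C@H]1O[Si](C)(C)C(C)(C)C
F2 | step 13 | (3R,4S)-8-(benzyloxy)-6-{(1S)-1-[5-(benzyloxy)-2-(1-(tert-butyldimethylsilyloxy)ethenyl)phenoxy]prop-2-en-1-yl}-3,4-bis(tert-butyldimethylsilyloxy)-2,2-dimethylchroman | CC1(C)Oc2c(OCc3ccccc3)cc([C@@H](Oc3cc(OCc4ccccc4)ccc3C(=C)O[Si](C)(C)C(C)(C)C)C=C)cc2[C@H](O[Si](C)(C)C(C)(C)C)[C@H]1O[Si](C)(C)C(C)(C)C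
F3 | step 13 | (2S)-7-(benzyloxy)-2-[(3R,4S)-8-(benzyloxy)-3,4-bis(tert-butyldimethylsilyloxy)-2,2-dimethylchroman-6-yl]-4-(tert-butyldimethylsilyloxy)-2H-chromene | CC1(C)Oc2c(OCc3ccccc3)cc([C@@H]3C=C(O[Si](C)(C)C(C)(C)C)c4ccc(OCc5ccccc5)cc4O3)cc2[C@H](O[Si](C)(C)C(C)(C)C)[C@H]1O[Si](C)(C)C(C)(C)C
F4 | step 12 | 4-(benzyloxy)-2-{(1S)-1-[(3R,4S)-8-(benzyloxy)-3,4-bis(tert-butyldimethylsilyloxy)-2,2-dimethylchroman-6-yl]prop-2-en-1-yloxy}benzaldehyde | CC1(C)Oc2c(OCc3ccccc3)cc([C@@H](Oc3cc(OCc4ccccc4)ccc3C=O)C=C)cc2[C@H](O[Si](C)(C)C(C)(C)C)[C@H]1O[Si](C)(C)C(C)(C)C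
F5 | step 14 | 2-{(2S,4RS)-7-(benzyloxy)-2-[(3R,4S)-8-(benzyloxy)-3,4-bis(tert-butyldimethylsilyloxy)-2,2-dimethylchroman-6-yl]chroman-4-yl}-1,3,2-benzodioxaborole | CC1(C)Oc2c(OCc3ccccc3)cc([C@@H]3CC(B4Oc5ccccc5O4)c4ccc(OCc5ccccc5)cc4O3)cc2[C@H](O[Si](C)(C)C(C)(C)C)[C@H]1O[Si](C)(C)C(C)(C)C
F6 | step 6 | (2E)-3-[(3R,4S)-8-(benzyloxy)-3,4-dihydroxy-2,2-dimethylchroman-6-yl]prop-2-enoic acid | CC1(C)Oc2c(OCc3ccccc3)cc(/C=C/C(=O)O)cc2[C@H](O)[C@H]1O
F7 | step 1 | 4-(allyloxy)-3-hydroxybenzaldehyde | O=Cc1ccc(OCC=C)c(O)c1
F8 | step 1 | 4-(allyloxy)-3-(benzyloxy)benzaldehyde | O=Cc1ccc(OCC=C)c(OCc2ccccc2)c1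
F9 | step 1 | 3-(benzyloxy)-4-hydroxybenzaldehyde | O=Cc1ccc(O)c(OCc2ccccc2)c1
A1 | alternative 1 | 3-(benzyloxy)-5-bromo-2-[(2-methyl-1-oxopropan-2-yl)oxy]benzaldehyde | O=CC(C)(C)Oc1c(C=O)cc(Br)cc1OCc1ccccc1
A2 | alternative 1 | (3S)-8-(benzyloxy)-6-bromo-3-hydroxy-2,2-dimethylchroman-4-one | CC1(C)Oc2c(OCc3ccccc3)cc(Br)cc2C(=O)[C@H]1O
A3 | alternative 2 | 2-(benzyloxy)-4-bromophenol | Oc1ccc(Br)cc1OCc1ccccc1
A4 | alternative 2 | (2S)-3,3-dimethyloxirane-2-carbaldehyde | O=C[C@H]1OC1(C)C
A5 | alternative 2 | (3R,4S)-8-(benzyloxy)-6-bromo-2,2-dimethylchroman-3,4-diol | CC1(C)Oc2c(OCc3ccccc3)cc(Br)cc2[C@H](O)[C@H]1O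
A6 | alternative 3 | 5-(benzyloxy)-2-iodophenol | Oc1cc(OCc2ccccc2)ccc1I
A7 | alternative 3 | (3R,4S)-8-(benzyloxy)-3,4-bis(tert-butyldimethylsilyloxy)-6-ethynyl-2,2-dimethylchroman | CC1(C)Oc2c(OCc3ccccc3)cc(C#C)cc2[C@H](O[Si](C)(C)C(C)(C)C)[C@H]1O[Si](C)(C)C(C)(C)C
A8 | alternative 3 | 7-(benzyloxy)-2-[(3R,4S)-8-(benzyloxy)-3,4-bis(tert-butyldimethylsilyloxy)-2,2-dimethylchroman-6-yl]-4H-chromen-4-one | CC1(C)Oc2c(OCc3ccccc3)cc(-c3cc(=O)c4ccc(OCc5ccccc5)cc4o3)cc2[C@H](O[Si](C)(C)C(C)(C)C)[C@H]1O[Si](C)(C)C(C)(C)C
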